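Readings and results stem from a simulated flask with constants of no real substance; noise was put on by code.

The alpha run left 37.4% of its electrophile after 10.0 min, and the delta run, with 3.7 equiv of free base instead of 1.7 equiv, left 17.4%.

| setting | alpha | delta | winter | summer |
|---|---|---|---|---|
| electrophile | 20 mM | 20 mM | 20 mM | 20 mM |
| free base | 1.7 equiv | 3.7 equiv | 1.20 equiv | 2.40 equiv |
| protonated nucleophile | 2.5 equiv | 2.5 equiv | 2.50 equiv | 2.50 equiv |
| remark | run made earlier | run made earlier |  |  |
| time |  |  | 10 min | 10 min |

| run | time / min | electrophile / % | target / % |
|---|---|---|---|
| alpha | 1.33 | 87.5 | 2.4 |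
| alpha | 3.00 | 73.2 | 1.7 |
| alpha | 4.00 | 66.0 | 1.6 |
| alpha | 6.00 | 54.1 | 1.9 |
| alpha | 8.00 | 44.7 | 1.0 |
| alpha | 10.0 | 37.4 | 0.9 |
| delta | 0.833 | 89.2 | 3.3 |
| delta | 1.33 | 81.8 | 3.5 |
| delta | 2.00 | 72.9 | 3.5 |
| delta | 3.00 | 62.1 | 2.6 |
| delta | 4.00 | 52.6 | 2.8 |
| delta | 6.00 | 37.6 | 2.4 |
| delta | 10.0 | 17.4 | 1.4 |

(readings scatter by 0.3 percentage points)

- part of the electrophile that has reacted at the end, winter
- part of the electrophile that has reacted at the end, summer
- what raising the equivalents of free base from its lowest to its highest value here does to the part of the electrophile that has reacted (changes below 5 percentage points count as none) (it rises / no change / it falls)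

- what was read earlier has a scatter of 0.3 percentage points, one standard deviation

At the last reading, target stands at 0.9% in alpha and 1.4% in delta, so you follow the loss of electrophile. If you take the rate as proportional to the fraction f left and integrate, f = exp(−kt), and each run gives a mean apparent pseudo-first-order constant k = ln(1/f)/t: 0.0983 /min for alpha and 0.175 /min for delta. It is a mean over the run: the same reckoning on delta's reading at 1.33 min gives 0.151 /min.

Call 0.740 the apparent order in free base: the logarithm of the ratio of two constants over that of the ratio of their equivalents.

You have two ways to a new constant. The power law with this order gives 0.0760 /min for winter and 0.127 /min for summer, so you reckon 53.2% and 71.9% reacted. The straight line through the two constants, with slope 0.0383 /min per equivalent, gives 54.7% and 71.4%.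

Summer lies between the runs, and the two ways differ there by 0.50 percentage points. Winter lies below alpha, and they differ by 1.5 points. The line is the suspect: carried down to zero equivalents it still reads 0.0332 /min, a third of alpha's constant, and neither run tests that. So you commit to the power law, a reckoned rise of 19 points against the margin of 5 points.

The forecast gave 55% for winter and 71% for summer, with the verdict it rises, and called winter “the larger extrapolation”.

The simulation gives 53.2% for winter and 72.0% for summer: it rises, by 19 points.

    electrophile + nucleophile → acid set free + target (k = 1.75 /M/s)
    nucleophile + acid set free ⇌ protonated nucleophile, settled at all times (K = 5.71 × 10⁵ /M)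
    acid set free + free base ⇌ salt of the base (K = 6.10 × 10⁵ /M, k = 17.4 /M/s)
    target → over-reaction product (k = 0.0387 /s)
    electrophile + target → side product (k = 0.790 /M/s)

These results give mean constants of 0.0760 /min for winter and 0.127 /min for summer, an order of 0.744 beside the 0.740 from the runs. Now apply the same reckoning to the charge, with the equivalents of the recipe and the time held. A neighbour of winter with 8.0 mM of electrophile leaves 63.5%, so its mean constant is 0.0454 /min and the order in charge at these equivalents is 0.563. For the neighbour with 80 mM this gives 0.166 /min, so you reckon 19.0% left. That flask holds 18.8% of its electrophile at the end.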